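Readings and results were generated by integration on assumed constants; the scatter is artificial.

Follow the pool.

| flask | J | E | remark | time |
|---|---|---|---|---|
| cedar | 0.10 M | 0.020 M | run made earlier |  |
| alder | 0.10 M | 0.045 M | run made earlier |  |
| ash | 0.050 M | 0.030 M | run made earlier |  |
| Saturday's | 0.10 M | 0.0300 M |  | 3.0 h |
| Tuesday's | 0.10 M | 0.0300 M |  | 1.5 h |

| run | time / min | Q / % | J / % | D / % | Z / % | G / % |
|---|---|---|---|---|---|---|
| cedar | 6.00 | 36 | 57 | 0 | 1 | 0 |
| cedar | 10.0 | 50 | 40 | 1 | 1 | 0 |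
| cedar | 20.0 | 61 | 15 | 0 | 5 | 4 |
| cedar | 40.0 | 64 | 3 | 5 | 14 | 3 |
| cedar | 80.0 | 50 | 0 | 2 | 20 | 13 |
| alder | 6.00 | 30 | 52 | 0 | 0 | 1 |
| alder | 10.0 | 45 | 34 | 0 | 1 | 1 |
| alder | 20.0 | 56 | 13 | 2 | 9 | 0 |
| alder | 40.0 | 58 | 0 | 0 | 14 | 4 |
| alder | 80.0 | 39 | 0 | 3 | 14 | 10 |
| ash | 6.00 | 34 | 54 | 0 | 1 | 0 |
| ash | 20.0 | 59 | 13 | 1 | 6 | 3 |
| ash | 30.0 | 61 | 8 | 0 | 9 | 1 |
| ash | 50.0 | 54 | 2 | 1 | 16 | 5 |
| ash | 80.0 | 44 | 1 | 2 | 15 | 13 |

(readings scatter by 1.5 percentage points)

- percent here means J units held: one L counts as two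
- reactions considered so far: J -> Q; Q <-> Z; Z -> G; G <-> D; J + G -> L; J + E -> X

- which of these there is most of at the end, counted by the J in it, Saturday's (G / Z / Q / D)
- which of these there is most of at the end, counted by the J in it, Tuesday's (G / Z / Q / D)
- how much there is at the end of the one of these that leads, in percent of the J charged: Saturday's
- how much there is at the end of the one of these that leads, in percent of the J charged: Tuesday's

- Saturday's and Tuesday's carry the same charge, so you reckon one curve and read it at 1.5 h and at 3.0 h.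
- Start with the main step, J to Q. Cedar's J reads 3 % at 40.0 min, earlier than either reading, so you treat J as passed on.
- Add J with E to X. At that time the listed species sum to 89.0 % in cedar and 76.0 % in alder. Those two runs bracket this E, so you keep their mean, 82.5 %, and read the gap as X and L.
- Add the rest. Take Q and Z as one pool, starting at 40.0 min from the cedar and alder mean of 75.0 %. The pool leak, the mean fall of the logarithm of Q plus Z per minute over the late readings of the three runs, an apparent first-order constant, is 0.00532 min⁻¹. Q's late share of the pool reads 73.2 %.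
- My reckoning for Tuesday's gives a pool of 57.5 %, so Q at 42.1 % stands above G and D together at 25.0 %.
- For Saturday's it gives a pool of 35.6 %, Q at 26.1 %, and G and D together at 46.9 %. On this reckoning G stands above Q if D stays under 21 percentage points, and D reads 2 % in cedar and 3 % in alder at 80.0 min.
- Now check the error of the mean. Cedar's leak by itself, 0.00271 min⁻¹, is slower and puts Saturday's Q at 37.6 %, above G and D together at 31.1 %. So Saturday's is the weaker call.
- The forecast names G at 30 % for Saturday's and Q at 43 % for Tuesday's, with the caution “If D instead keeps growing slowly, G and Q come close”. My reckoning gives G and D only as a sum.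

- The flasks bear the forecast out: Saturday's ends with G at 28.8 % over Q at 23.7 %, and Tuesday's with Q at 43.6 %.

    J → Q (k = 0.0780 min⁻¹)
    Q ⇌ Z (K = 1.70, k = 0.00930 min⁻¹)
    Z → G (k = 0.0190 min⁻¹)
    G ⇌ D (K = 1.30, k = 0.00920 min⁻¹)
    J + G → L (k = 0.0900 M⁻¹ min⁻¹)
    J + E → X (k = 0.920 M⁻¹ min⁻¹)

- Saturday's pool stands at 35.6 % against the reckoned 35.6 %, and its D of 17.1 % stays under the reckoned room. Read sooner, Saturday's flask has another leader. For the neighbour, Saturday's flask left until 80 min, the leak gives a pool of 60.6 %, with Q at 44.4 % above G and D together at 21.9 %. That neighbour holds a pool of 64.3 %, and Q leads at 46.8 % with G at 13.7 %.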